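Follow one molecule of partner through this flask and ask where it comes to rest.

- north-west: solid substrate 0.10 M; partner 0.22 M; second substrate 0.50 M (in portions, 3); run made earlier; portions every 4.0 s
- flask: solid substrate 0.10 M; partner 0.110 M; second substrate 0.500 M (in portions, 3); time 4.0 min; the portions of second substrate follow each other after 4.0 s, the first at the start

north-west run (percent of the solid substrate charged)

| time / s | solid substrate / % | target / % | starting material / % |
|---|---|---|---|
| 10.0 | 40.3 | 14.0 | 46.5 |
| 20.0 | 9.7 | 14.2 | 75.3 |
| 30.0 | 0 | 12.7 | 88.3 |
| 40.0 | 0.8 | 11.9 | 88.7 |
| 50.0 | 0 | 11.5 | 88.1 |

(each reading ± 0.5 percentage points)

- as a solid, counted per litre of solution: solid substrate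
- at the start none of the solid substrate is in solution
- what has only dissolved of solid substrate counts as not reacted
- the reaction counts as stopped when no species that holds the solid substrate changes by six tenths of a point or more over the second half of the time
- starting material means what is dissolved; the solid is not counted in it

- at 4.0 min, what has stopped the reaction, if anything has (for what has run out or reacted, a solid counts together with what of it has only dissolved) (all of the solid substrate has reacted / forward and back rates have come level / the partner has run out first / it is still moving)
- part of the solid substrate that has turned into other species by 4.0 min (what has only dissolved does not count)
- target at 4.0 min, in percent of the solid substrate charged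
- starting material at 4.0 min, in percent of the solid substrate charged

Begin with the main step by itself: starting material takes up partner and gives target. This flask holds 0.110 M of partner against 0.10 M of solid substrate, so the charge allows target up to 100%.

Yet the north-west run, with 0.22 M of partner, ends at 11.5% target. So add a second step. Second substrate, charged at 0.50 M, holds partner too, and I assume it holds what target does not. Your molecule of partner now stands at a fork. The last step in target, 0.4 percentage points, lies within the scatter of 0.5 points, so I read the end of that run as a balance: thermodynamic control.

There [target]/[starting material] reads 0.131. Free second substrate is 0.292 M and partner held on it 0.208 M. That gives 0.182, a reading I call the fork quotient, [target][second substrate] / ([starting material][partner on second substrate]).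

In this flask [starting material] is 0.10 M − [target], held partner is 0.110 M − [target], and free second substrate is 0.390 M + [target]. The quadratic gives target 4.65% and starting material 95.3%. So the balance of the two steps, each running both ways, gives target 4.65%; the 100% above was a ceiling from the charge, not a yield of the main step by itself.

Now add the dissolving. In the north-west run solid substrate reads 0% at 30.0 s, and the three readings sum to 99.6% at 50.0 s. I therefore leave the number as it is. This flask runs for 4.0 min, so I expect forward and back rates level.

The forecast, with “the second substrate pushing it back”, says forward and back rates have come level, with target 6.1% and starting material 93.9%, so it stands higher in target than my reckoning.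

This flask gives forward and back rates have come level, conversion 4.79%, target 4.79% and starting material 95.2%.

    starting material + partner ⇌ target (K = 9.30 M⁻¹, k = 0.680 M⁻¹ s⁻¹)
    second substrate + partner ⇌ second product (K = 46.0 M⁻¹, k = 0.680 M⁻¹ s⁻¹)
    solid substrate ⇌ starting material, rate k3*(cs3 - [starting material]) while solid is left; crystals form when [starting material] > cs3 (solubility = 0.0960 M, k = 0.0870 s⁻¹)
    partner → decomposition product (k = 5.90 × 10⁻⁵ s⁻¹)

This flask's own values put the fork quotient at 0.189, against 0.182 from the north-west run. At the asked time, second substrate, partner and second product in this flask relax with a half-life of 2.38 s, far shorter than 4.0 min. Target in this flask reads 4.81% at 1.5 min and 4.76% at 40.0 min. For the neighbour flask with 0.28 M of partner, the quotient gives target 16.9%, and that flask gives 16.0%.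

The earlier runs and the new flask were generated by integration for substances that don't exist, and the scatter is random.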